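**Retrosynthetic overview**
1. The strategy rests on the benzylic CH of the side chain: it is bonded to an aryl carbon whose ortho carbon carries OH and to CH2–CH(CH3)2. These atoms are C4, C4a/C8a–O1 and C3/C2 of a 2,2-dimethylchroman whose O1–C2 bond has been cleaved reductively, so the target is traced back to 5,7-dihydroxy-6,8-diformyl-2,2-dimethylchroman 26.
2. Chroman 26 comes from a three-component Knoevenagel/hetero-Diels–Alder reaction of diformylphloroglucinol 24, the α-quaternary keto aldehyde 21 and 2-methylpropene, which forms C4–C4a, C3–C4 and O1–C2.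
3. Keto aldehyde 21 comes from cyclopentene ester 17 by hydroboration–oxidation, ester reduction and double oxidation. The cyclopentene–cyclopropane bond of 17 comes from a Negishi coupling of enol triflate 12 with a cis-cyclopropylzinc reagent.
4. The cyclopropylzinc comes from copper-catalysed enantioselective carbomagnesiation of 3,3-dimethylcyclopropene, and the quaternary centre from auxiliary-controlled methylation of methyl 2-oxocyclopentanecarboxylate.
5. Ring order: cyclopropane (step 1; the cyclopentane and benzene rings are bought), dihydropyran (step 12), which is opened again in step 13.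

Key step: step 12

Assumption: the absolute sense of the two reagent-controlled steps (5 and 7) is assigned by analogy; should either prove opposite, D-valine tert-butyl ester or the mirror-image ligand is used and nothing else changes.

**Step 1**
Reactants: 1 2-methylpropene
Product: 2 1,1-dibromo-2,2-dimethylcyclopropane
Conditions: CHBr3, KOtBu, pentane, −20 °C → rt
Reagents that add atoms: bromoform, BrC(Br)Br
Why: α-Elimination of bromoform gives dibromocarbene, which should add to the electron-rich 1,1-disubstituted alkene in a [2+1] dihalocarbene cyclopropanation; no stereocentre is formed.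

**Step 2**
Reactants: 2 1,1-dibromo-2,2-dimethylcyclopropane
Product: 3 1-bromo-2,2-dimethylcyclopropane (racemic)
Conditions: Bu3SnH (1.0 equiv), neat, 35 °C
Reagents that add atoms: none
Why: Radical-chain hydrodebromination with tin hydride should stop after the first bromine because the remaining cyclopropyl C–Br bond is abstracted much more slowly; the new stereocentre is racemic and is erased in step 3.

**Step 3**
Reactants: 3 1-bromo-2,2-dimethylcyclopropane
Product: 4 3,3-dimethylcyclopropene
Conditions: KOtBu, DMSO, 20 → 50 °C, N2 sweep into a −78 °C trap, kept as a titrated t-BuOMe solution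
Reagents that add atoms: none
Why: Base-induced 1,2-dehydrobromination (E2) should give the cyclopropene, and the quaternary C3 leaves no allylic hydrogen for isomerisation to a methylenecyclopropane.

**Step 4**
Reactants: 5 methyl 2-oxocyclopentane-1-carboxylate; 6 L-valine tert-butyl ester
Product: 7 methyl 2-{[(2S)-1-tert-butoxy-3-methyl-1-oxobutan-2-yl]amino}cyclopent-1-ene-1-carboxylate
Conditions: BF3·OEt2 (cat.), benzene, reflux, Dean–Stark
Reagents that add atoms: none
Why: Enamine formation: the amine condenses with the ketone of the β-keto ester to the conjugated, hydrogen-bonded enamino ester while water is removed azeotropically.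

**Step 5**
Reactants: 7 methyl 2-{[(2S)-1-tert-butoxy-3-methyl-1-oxobutan-2-yl]amino}cyclopent-1-ene-1-carboxylate
Product: 10 methyl (1S)-1-methyl-2-oxocyclopentane-1-carboxylate, via lithium aza-enolate 8 (not isolated), via methylated imine 9 (not isolated)
Conditions: LiN(iPr)2, toluene, THF (1.2 equiv), −78 °C; MeI, −78 → −40 °C; then 1 M aq. HCl, rt
Reagents that add atoms: iodomethane, CI; water, O
Why: Auxiliary-controlled aza-enolate alkylation: lithium is chelated between nitrogen and the tert-butyl ester carbonyl, the isopropyl group screens one face and methyl iodide should enter from the other, setting the quaternary stereocentre as (S); imine hydrolysis then releases the keto ester and the auxiliary.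

**Step 6**
Reactants: 10 methyl (1S)-1-methyl-2-oxocyclopentane-1-carboxylate
Product: 12 methyl (1S)-1-methyl-2-{[(trifluoromethyl)sulfonyl]oxy}cyclopent-2-ene-1-carboxylate, via potassium enolate 11 (not isolated)
Conditions: KN(SiMe3)2, THF, −78 °C; PhNTf2, −78 → 0 °C
Reagents that add atoms: N-phenylbis(trifluoromethanesulfonimide), O=S(=O)(N(c1ccccc1)S(=O)(=O)C(F)(F)F)C(F)(F)F
Why: Enol triflate formation: the ketone can enolise only towards C3 because C1 is quaternary, so O-sulfonylation should give one regioisomer, the non-nucleophilic base avoids retro-Claisen cleavage, and the stereocentre is untouched.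

**Step 7**
Reactants: 13 2-(2-bromoethyl)-2-methyl-1,3-dioxolane; 4 3,3-dimethylcyclopropene; 12 methyl (1S)-1-methyl-2-{[(trifluoromethyl)sulfonyl]oxy}cyclopent-2-ene-1-carboxylate
Product: 17 methyl (1S)-2-{(1S,3R)-2,2-dimethyl-3-[2-(2-methyl-1,3-dioxolan-2-yl)ethyl]cyclopropyl}-1-methylcyclopent-2-ene-1-carboxylate, via alkyl Grignard reagent 14 (not isolated), via cyclopropylmagnesium bromide 15 (not isolated), via cyclopropylzinc chloride 16 (not isolated)
Conditions: 13, Mg, THF, 20 °C; then 4 (1.3 equiv), CuBr·SMe2 (5 mol %), (R)-1-[(S)-2-(diphenylphosphino)ferrocenyl]ethyldicyclohexylphosphine (6 mol %), t-BuOMe, −40 → 0 °C; ZnCl2, THF, 0 °C; then 12, Pd(OAc)2 (5 mol %), SPhos (10 mol %), 50 °C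
Reagents that add atoms: none
Why: Copper-catalysed enantioselective carbomagnesiation adds the alkyl group and magnesium syn across the strained C=C, so chain and metal are cis and the chiral bisphosphine–copper complex selects between the two enantiomeric modes of addition; the configurationally stable cyclopropyl–metal bond is then exchanged to zinc and joined to the alkenyl triflate by Negishi coupling with retention, and because 12 is one enantiomer any minor-enantiomer cyclopropyl reagent should end up as a separable diastereomer.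

**Step 8**
Reactants: 17 methyl (1S)-2-{(1S,3R)-2,2-dimethyl-3-[2-(2-methyl-1,3-dioxolan-2-yl)ethyl]cyclopropyl}-1-methylcyclopent-2-ene-1-carboxylate
Product: 19 methyl (1S,2R,3R)-2-{(1R,3R)-2,2-dimethyl-3-[2-(2-methyl-1,3-dioxolan-2-yl)ethyl]cyclopropyl}-3-hydroxy-1-methylcyclopentane-1-carboxylate, via alkylborane 18 (not isolated)
Conditions: BH3·THF (2 equiv), THF, 0 °C → rt; then 3 M NaOH, 30 % H2O2, 0 °C → rt
Reagents that add atoms: hydrogen peroxide, OO
Why: Hydroboration–oxidation: boron goes to the less substituted olefinic carbon C3 and hydrogen to C2 in a syn four-centre addition, expected from the face anti to the methyl group of the neighbouring quaternary carbon (the flatter ester side, with the better σ-donor C–CH3 bond anti to the forming bonds), so that H at C2 and OH at C3 lie cis to the ester and the cyclopropyl ends cis to methyl; oxidation proceeds with retention.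

**Step 9**
Reactants: 19 methyl (1S,2R,3R)-2-{(1R,3R)-2,2-dimethyl-3-[2-(2-methyl-1,3-dioxolan-2-yl)ethyl]cyclopropyl}-3-hydroxy-1-methylcyclopentane-1-carboxylate
Product: 20 (1R,2R,3S)-2-{(1R,3R)-2,2-dimethyl-3-[2-(2-methyl-1,3-dioxolan-2-yl)ethyl]cyclopropyl}-3-(hydroxymethyl)-3-methylcyclopentan-1-ol
Conditions: LiAlH4, THF, 0 °C → rt; H2O, 15 % aq. NaOH work-up
Reagents that add atoms: none
Why: Hydride reduction of the neopentyl-type ester to the primary alcohol should proceed without touching the dioxolane or any stereocentre.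

**Step 10**
Reactants: 20 (1R,2R,3S)-2-{(1R,3R)-2,2-dimethyl-3-[2-(2-methyl-1,3-dioxolan-2-yl)ethyl]cyclopropyl}-3-(hydroxymethyl)-3-methylcyclopentan-1-ol
Product: 21 (1S,2R)-2-{(1R,3R)-2,2-dimethyl-3-[2-(2-methyl-1,3-dioxolan-2-yl)ethyl]cyclopropyl}-1-methyl-3-oxocyclopentane-1-carbaldehyde
Conditions: Dess–Martin periodinane (2.6 equiv), CH2Cl2, 0 °C → rt
Reagents that add atoms: none
Why: Dess–Martin oxidation should convert both alcohols in one operation under near-neutral, base-free conditions, so that C2 (now α to the ketone) is not epimerised; the aldehyde has no α-hydrogen and the 1,4-dicarbonyl array cannot undergo retro-aldol cleavage.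

**Step 11**
Reactants: 22 benzene-1,3,5-triol (phloroglucinol)
Product: 24 2,4,6-trihydroxybenzene-1,3-dicarbaldehyde, via bis-iminium salt 23 (not isolated)
Conditions: POCl3 (2.2 equiv), DMF (2.2 equiv), 1,4-dioxane, 0 °C → rt; then H2O, rt
Reagents that add atoms: N,N-dimethylformamide, CN(C)C=O; water, O
Why: Vilsmeier–Haack formylation: the chloroiminium ion substitutes the very electron-rich ring twice, the third position being spared by stoichiometry and by deactivation through the two iminium groups, and hydrolysis gives the dialdehyde.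

**Step 12**
Reactants: 21 (1S,2R)-2-{(1R,3R)-2,2-dimethyl-3-[2-(2-methyl-1,3-dioxolan-2-yl)ethyl]cyclopropyl}-1-methyl-3-oxocyclopentane-1-carbaldehyde; 24 2,4,6-trihydroxybenzene-1,3-dicarbaldehyde; 1 2-methylpropene
Product: 26 (4S)-4-{(1R,2R)-2-[(1R,3R)-2,2-dimethyl-3-[2-(2-methyl-1,3-dioxolan-2-yl)ethyl]cyclopropyl]-1-methyl-3-oxocyclopentyl}-5,7-dihydroxy-2,2-dimethyl-3,4-dihydro-2H-chromene-6,8-dicarbaldehyde, via o-quinone methide 25 (not isolated)
Conditions: 24 (1.0 equiv), 21 (1.1 equiv), 1 (ca. 20 equiv, condensed), ethylenediammonium diacetate (20 mol %), 4 Å MS, MeCN, sealed tube, 60 °C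
Reagents that add atoms: none
Why: Amine-catalysed Knoevenagel condensation (through the iminium ion of 21) at the one unsubstituted ring carbon of 24, followed by loss of the amine, should give the electron-poor o-quinone methide 25; because the formyl group of 21 sits on a fully substituted carbon, neither aldol self-condensation nor isomerisation of 25 to a 2-vinylphenol can drain it. 2-Methylpropene then adds in an inverse-electron-demand hetero-Diels–Alder reaction, the closest known type being the three-component assembly of chromans from formylated phloroglucinols, aldehydes and alkenes. The dihydropyran ring is closed by this intermolecular [4+2] cycloaddition itself, concerted but asynchronous: the CH2 terminus of the alkene bonds first to the exocyclic carbon (C3–C4) and the carbonyl oxygen then bonds to the tertiary carbon (O1–C2), which fixes the regiochemistry. The one new stereocentre, C4, is controlled by the adjacent quaternary carbon (1,2-induction): with the ring CH2 (C5 of the cyclopentane) eclipsing the exocyclic C=C to relieve allylic strain, the alkene must approach anti to the C2 ring branch and past the methyl group to give (4S). The step needs this facial selectivity, which the conformational bias may supply only moderately (the C4 epimer would be removed by chromatography). It also needs cycloaddition to outrun capture of 25 by a second molecule of 24, which the shielded neopentyl-type quinone methide carbon and the large excess of alkene should secure.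

**Step 13**
Reactants: 26 (4S)-4-{(1R,2R)-2-[(1R,3R)-2,2-dimethyl-3-[2-(2-methyl-1,3-dioxolan-2-yl)ethyl]cyclopropyl]-1-methyl-3-oxocyclopentyl}-5,7-dihydroxy-2,2-dimethyl-3,4-dihydro-2H-chromene-6,8-dicarbaldehyde
Product: 27 5-{(1S)-3-chloro-1-[(1R,2R)-2-[(1R,3R)-2,2-dimethyl-3-(3-oxobutyl)cyclopropyl]-1-methyl-3-oxocyclopentyl]-3-methylbutyl}-2,4,6-trihydroxybenzene-1,3-dicarbaldehyde
Conditions: BCl3 (1 M in CH2Cl2, 6 equiv), CH2Cl2, −78 → −30 °C; ice-cold 0.5 M aq. HCl quench, cold extraction, crude used at once
Reagents that add atoms: boron trichloride, ClB(Cl)Cl; water, O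
Why: Lewis-acid cleavage of a tert-alkyl aryl ether (SN1): boron, held by the C8 formyl oxygen and the neighbouring phenoxide next to O1, should ionise the tertiary C2–O1 bond and chloride captures the cation, while the same reagent opens the dioxolane, which the aqueous quench hydrolyses to the methyl ketone; a silane/acid reduction of the cation is deliberately avoided because it would also reduce the aryl aldehydes and the ketones, and no stereocentre is involved.

**Step 14**
Reactants: 27 5-{(1S)-3-chloro-1-[(1R,2R)-2-[(1R,3R)-2,2-dimethyl-3-(3-oxobutyl)cyclopropyl]-1-methyl-3-oxocyclopentyl]-3-methylbutyl}-2,4,6-trihydroxybenzene-1,3-dicarbaldehyde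
Product: 28 macrocarpal N, 5-{(1S)-1-[(1R,2R)-2-[(1R,3R)-2,2-dimethyl-3-(3-oxobutyl)cyclopropyl]-1-methyl-3-oxocyclopentyl]-3-methylbutyl}-2,4,6-trihydroxybenzene-1,3-dicarbaldehyde
Conditions: Bu3SnH (3 equiv), AIBN (0.3 equiv, portionwise), benzene, 80 °C
Reagents that add atoms: none
Why: Tin hydride radical-chain dehalogenation: the stannyl radical abstracts chlorine and the tertiary alkyl radical takes hydrogen from Bu3SnH, conditions that should leave phenols, aldehydes, ketones and the remote cyclopropane untouched and do not involve any stereocentre.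

**Compound list**
1 | 2-methylpropene | CC(C)=C | starting material
2 | 1,1-dibromo-2,2-dimethylcyclopropane | CC1(C)CC1(Br)Br | intermediate
3 | 1-bromo-2,2-dimethylcyclopropane (racemic) | CC1(C)CC1Br | intermediate
4 | 3,3-dimethylcyclopropene | CC1(C)C=C1 | intermediate
5 | methyl 2-oxocyclopentane-1-carboxylate | COC(=O)C1CCCC1=O | starting material
6 | L-valine tert-butyl ester | CC(C)[C@H](N)C(=O)OC(C)(C)C | starting material
7 | methyl 2-{[(2S)-1-tert-butoxy-3-methyl-1-oxobutan-2-yl]amino}cyclopent-1-ene-1-carboxylate | COC(=O)C1=C(N[C@@H](C(C)C)C(=O)OC(C)(C)C)CCC1 | intermediate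
8 | N-lithio derivative of 7 (lithium aza-enolate) | COC(=O)C1=C(N([Li])[C@@H](C(C)C)C(=O)OC(C)(C)C)CCC1 | intermediate
9 | methyl (1S)-2-{[(2S)-1-tert-butoxy-3-methyl-1-oxobutan-2-yl]imino}-1-methylcyclopentane-1-carboxylate | CC(C)[C@H](N=C2CCC[C@]2(C)C(=O)OC)C(=O)OC(C)(C)C | intermediate
10 | methyl (1S)-1-methyl-2-oxocyclopentane-1-carboxylate | O=C1CCC[C@]1(C)C(=O)OC | intermediate
11 | potassium (5S)-5-(methoxycarbonyl)-5-methylcyclopent-1-en-1-olate | [K+].[O-]C1=CCC[C@]1(C)C(=O)OC | intermediate
12 | methyl (1S)-1-methyl-2-{[(trifluoromethyl)sulfonyl]oxy}cyclopent-2-ene-1-carboxylate | O=S(=O)(OC1=CCC[C@]1(C)C(=O)OC)C(F)(F)F | intermediate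
13 | 2-(2-bromoethyl)-2-methyl-1,3-dioxolane | CC1(CCBr)OCCO1 | starting material
14 | [2-(2-methyl-1,3-dioxolan-2-yl)ethyl]magnesium bromide | CC1(CC[Mg]Br)OCCO1 | intermediate
15 | {(1S,3S)-2,2-dimethyl-3-[2-(2-methyl-1,3-dioxolan-2-yl)ethyl]cyclopropyl}magnesium bromide (chain and metal cis) | CC3(OCCO3)CC[C@@H]1[C@H]([Mg]Br)C1(C)C | intermediate
16 | {(1S,3S)-2,2-dimethyl-3-[2-(2-methyl-1,3-dioxolan-2-yl)ethyl]cyclopropyl}zinc chloride (chain and metal cis) | CC3(OCCO3)CC[C@@H]1[C@H]([Zn]Cl)C1(C)C | intermediate
17 | methyl (1S)-2-{(1S,3R)-2,2-dimethyl-3-[2-(2-methyl-1,3-dioxolan-2-yl)ethyl]cyclopropyl}-1-methylcyclopent-2-ene-1-carboxylate (cis-cyclopropane) | CC3(OCCO3)CC[C@@H]1[C@H](C2=CCC[C@]2(C)C(=O)OC)C1(C)C | intermediate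
18 | methyl (1S,2R,3R)-3-boranyl-2-{(1R,3R)-2,2-dimethyl-3-[2-(2-methyl-1,3-dioxolan-2-yl)ethyl]cyclopropyl}-1-methylcyclopentane-1-carboxylate (BH2 and 2-H cis to the ester) | CC3(OCCO3)CC[C@@H]1[C@H]([C@H]2[C@H](B)CC[C@]2(C)C(=O)OC)C1(C)C | intermediate
19 | methyl (1S,2R,3R)-2-{(1R,3R)-2,2-dimethyl-3-[2-(2-methyl-1,3-dioxolan-2-yl)ethyl]cyclopropyl}-3-hydroxy-1-methylcyclopentane-1-carboxylate | CC3(OCCO3)CC[C@@H]1[C@H]([C@H]2[C@H](O)CC[C@]2(C)C(=O)OC)C1(C)C | intermediate
20 | (1R,2R,3S)-2-{(1R,3R)-2,2-dimethyl-3-[2-(2-methyl-1,3-dioxolan-2-yl)ethyl]cyclopropyl}-3-(hydroxymethyl)-3-methylcyclopentan-1-ol | CC3(OCCO3)CC[C@@H]1[C@H]([C@H]2[C@H](O)CC[C@]2(C)CO)C1(C)C | intermediate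
21 | (1S,2R)-2-{(1R,3R)-2,2-dimethyl-3-[2-(2-methyl-1,3-dioxolan-2-yl)ethyl]cyclopropyl}-1-methyl-3-oxocyclopentane-1-carbaldehyde | CC3(OCCO3)CC[C@@H]1[C@H]([C@H]2C(=O)CC[C@]2(C)C=O)C1(C)C | intermediate
22 | benzene-1,3,5-triol (phloroglucinol) | Oc1cc(O)cc(O)c1 | starting material
23 | N,N'-[(2,4,6-trihydroxy-1,3-phenylene)dimethylidyne]bis(N-methylmethanaminium) dichloride | C[N+](C)=Cc1c(O)cc(O)c(C=[N+](C)C)c1O.[Cl-].[Cl-] | intermediate
24 | 2,4,6-trihydroxybenzene-1,3-dicarbaldehyde (diformylphloroglucinol) | O=Cc1c(O)cc(O)c(C=O)c1O | intermediate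
25 | 5-{[(1R,2R)-2-{(1R,3R)-2,2-dimethyl-3-[2-(2-methyl-1,3-dioxolan-2-yl)ethyl]cyclopropyl}-1-methyl-3-oxocyclopentyl]methylidene}-2,4-dihydroxy-6-oxocyclohexa-1,3-diene-1,3-dicarbaldehyde (alkene geometry not defined) | CC3(OCCO3)CC[C@@H]1[C@H]([C@H]2C(=O)CC[C@]2(C)C=C4C(=O)C(C=O)=C(O)C(C=O)=C4O)C1(C)C | intermediate
26 | (4S)-4-{(1R,2R)-2-[(1R,3R)-2,2-dimethyl-3-[2-(2-methyl-1,3-dioxolan-2-yl)ethyl]cyclopropyl]-1-methyl-3-oxocyclopentyl}-5,7-dihydroxy-2,2-dimethyl-3,4-dihydro-2H-chromene-6,8-dicarbaldehyde | CC3(OCCO3)CC[C@@H]1[C@H]([C@H]2C(=O)CC[C@]2(C)[C@@H]4CC(C)(C)Oc5c4c(O)c(C=O)c(O)c5C=O)C1(C)C | intermediate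
27 | 5-{(1S)-3-chloro-1-[(1R,2R)-2-[(1R,3R)-2,2-dimethyl-3-(3-oxobutyl)cyclopropyl]-1-methyl-3-oxocyclopentyl]-3-methylbutyl}-2,4,6-trihydroxybenzene-1,3-dicarbaldehyde | CC(=O)CC[C@@H]1[C@H]([C@H]2C(=O)CC[C@]2(C)[C@H](CC(C)(C)Cl)c2c(O)c(C=O)c(O)c(C=O)c2O)C1(C)C | intermediate
28 | macrocarpal N, 5-{(1S)-1-[(1R,2R)-2-[(1R,3R)-2,2-dimethyl-3-(3-oxobutyl)cyclopropyl]-1-methyl-3-oxocyclopentyl]-3-methylbutyl}-2,4,6-trihydroxybenzene-1,3-dicarbaldehyde | CC(=O)CC[C@@H]1[C@H]([C@H]2C(=O)CC[C@]2(C)[C@H](CC(C)C)c2c(O)c(C=O)c(O)c(C=O)c2O)C1(C)C | target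

**Step count and risks**
Total step count: 14. Longest linear sequence: 10 steps (steps 4–10 and 12–14 from methyl 2-oxocyclopentane-1-carboxylate; equally steps 1–3, 7–10 and 12–14 from 2-methylpropene).

The three steps most likely to fail:

1. Step 12. The condensation at the neopentyl-type formyl group may be slow, so that the quinone methide, present only in low concentration, is captured by a second phloroglucinol or by water instead of the alkene; facial discrimination may also be weak at the temperature the condensation demands. The fallback separates the two events. It sets out from 21 and 24, which are condensed in the presence of 4-methylbenzenesulfinic acid (catalytic ethylenediammonium diacetate, CH2Cl2, 4 Å MS) so that the quinone methide is trapped as the isolable benzylic sulfone 5-{[(1S,2R)-2-{(1R,3R)-2,2-dimethyl-3-[2-(2-methyl-1,3-dioxolan-2-yl)ethyl]cyclopropyl}-1-methyl-3-oxocyclopentyl][(4-methylphenyl)sulfonyl]methyl}-2,4,6-trihydroxybenzene-1,3-dicarbaldehyde F1. Treatment of this sulfone with Cs2CO3 in CH2Cl2 saturated with 2-methylpropene (sealed tube, 0 → 25 °C) regenerates 25 under non-acidic conditions at low temperature, where the cycloaddition should be more face-selective, and the route is rejoined at 26.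

2. Step 13. The tertiary carbocation may fragment with loss of 2-methylpropene (reversal of the cycloaddition), and the liberated phenol may close again onto the tertiary chloride during isolation. The fallback sets out from 26 and never frees the phenol next to a tertiary halide. Pyridinium p-toluenesulfonate in wet acetone removes the dioxolane to give (4S)-4-{(1R,2R)-2-[(1R,3R)-2,2-dimethyl-3-(3-oxobutyl)cyclopropyl]-1-methyl-3-oxocyclopentyl}-5,7-dihydroxy-2,2-dimethyl-3,4-dihydro-2H-chromene-6,8-dicarbaldehyde F2. N,O-Bis(trimethylsilyl)acetamide and Me3SiI (CH2Cl2, −20 °C) then silylate the phenols and cleave the tertiary ether in one operation to the ring-opened iodide 5-{(1S)-3-iodo-1-[(1R,2R)-2-[(1R,3R)-2,2-dimethyl-3-(3-oxobutyl)cyclopropyl]-1-methyl-3-oxocyclopentyl]-3-methylbutyl}-2,4,6-tris(trimethylsilyloxy)benzene-1,3-dicarbaldehyde F3, whose silylated oxygen cannot re-close. Bu3SnH and Et3B/air are added to the same flask at 0 °C, and a methanolic citric acid work-up removes the silyl groups, so the route is rejoined directly at 28.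

3. Step 8. Borane may add with poor or inverted facial selectivity (attack syn to the quaternary methyl group), which would give the C2/C3 diastereomer. The fallback sets out from 17 and replaces substrate control by delivery from the ester. A carbonyl-directed rhodium-catalysed hydroboration (pinacolborane, Rh(nbd)2BF4 2 mol %, P(OPh)3 4 mol %, THF, 40 °C) binds the metal to the ester carbonyl, so that H and B are transferred to the ester face and the product is methyl (1S,2R,3R)-2-{(1R,3R)-2,2-dimethyl-3-[2-(2-methyl-1,3-dioxolan-2-yl)ethyl]cyclopropyl}-1-methyl-3-(4,4,5,5-tetramethyl-1,3,2-dioxaborolan-2-yl)cyclopentane-1-carboxylate F4. Oxidation with NaBO3·4H2O in THF/H2O rejoins the route at 19. A further safeguard exists for C2: once the bulky chromanyl group is in place (after step 12), the cyclopropyl strongly prefers to lie trans to it, so any erosion at C2 could be corrected there by base equilibration (NaOMe, MeOH).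

**Further compounds**
F1 | step 12 | 5-{[(1S,2R)-2-{(1R,3R)-2,2-dimethyl-3-[2-(2-methyl-1,3-dioxolan-2-yl)ethyl]cyclopropyl}-1-methyl-3-oxocyclopentyl][(4-methylphenyl)sulfonyl]methyl}-2,4,6-trihydroxybenzene-1,3-dicarbaldehyde (mixture at the sulfonyl-bearing carbon) | CC3(OCCO3)CC[C@@H]1[C@H]([C@H]2C(=O)CC[C@]2(C)C(c4c(O)c(C=O)c(O)c(C=O)c4O)S(=O)(=O)c5ccc(C)cc5)C1(C)C
F2 | step 13 | (4S)-4-{(1R,2R)-2-[(1R,3R)-2,2-dimethyl-3-(3-oxobutyl)cyclopropyl]-1-methyl-3-oxocyclopentyl}-5,7-dihydroxy-2,2-dimethyl-3,4-dihydro-2H-chromene-6,8-dicarbaldehyde | CC(=O)CC[C@@H]1[C@H]([C@H]2C(=O)CC[C@]2(C)[C@@H]4CC(C)(C)Oc5c4c(O)c(C=O)c(O)c5C=O)C1(C)C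
F3 | step 13 | 5-{(1S)-3-iodo-1-[(1R,2R)-2-[(1R,3R)-2,2-dimethyl-3-(3-oxobutyl)cyclopropyl]-1-methyl-3-oxocyclopentyl]-3-methylbutyl}-2,4,6-tris(trimethylsilyloxy)benzene-1,3-dicarbaldehyde | CC(=O)CC[C@@H]1[C@H]([C@H]2C(=O)CC[C@]2(C)[C@H](CC(C)(C)I)c2c(O[Si](C)(C)C)c(C=O)c(O[Si](C)(C)C)c(C=O)c2O[Si](C)(C)C)C1(C)C
F4 | step 8 | methyl (1S,2R,3R)-2-{(1R,3R)-2,2-dimethyl-3-[2-(2-methyl-1,3-dioxolan-2-yl)ethyl]cyclopropyl}-1-methyl-3-(4,4,5,5-tetramethyl-1,3,2-dioxaborolan-2-yl)cyclopentane-1-carboxylate | CC3(OCCO3)CC[C@@H]1[C@H]([C@H]2[C@H](B4OC(C)(C)C(C)(C)O4)CC[C@]2(C)C(=O)OC)C1(C)C
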